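**Plan**
- The last retrosynthetic cut is between the benzylic carbon C7 and the 4-hydroxyphenyl ring (aryl Grignard reagent plus a ring-A aldehyde; the carbinol oxygen leaves by hydrogenolysis together with the benzyl ethers).
- Ring A is then opened at C1–C2. Its oxygens on C3 and C5, the arylethyl chain on C1 and the carbon C7 on C2 map onto the alternate ketones, the chain-end ketone and the ester carbon of a linear 3,5,7-triketo ester, so ring A can be built as a resorcylate by aldol closure.
- The triketo ester is cut between chain C-6 and C-7 into the trianion of methyl 3,5-dioxohexanoate (from dehydroacetic acid) and the N-methoxy-N-methylamide of O-benzylated 3-(3-hydroxyphenyl)propanoic acid.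
- Forward: the chain is assembled (steps 1–4), ring A is closed (step 5; the only ring made, the other two arenes are bought), then O-methylation, ester to aldehyde, aryl addition and global hydrogenolysis follow.
- Stereochemistry: the target is achiral; the one carbinol centre that appears (compound 16) is racemic and becomes CH2 in the last step.

Key step: step 5

Remark: the target has no stereogenic element, so "single enantiomer" is taken to mean the achiral constitution given by the SMILES.

**Step 1**
Reactants: 1 dehydroacetic acid
Product: 3 methyl 3,5-dioxohexanoate, via methyl 2-acetyl-3,5-dioxohexanoate 2 (not isolated)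
Conditions: Mg(OMe)2 (2 equiv, commercial solution), MeOH, reflux; then cold 1 M HCl
Reagents that add atoms: methanol, CO; magnesium methoxide, [Mg+2].C[O-].C[O-]
Why: Methoxide opens the pyranone lactone to the acyclic tricarbonyl ester 2, whose magnesium chelate should lose the C-acetyl group as methyl acetate by retro-Claisen cleavage, a well-established methanolysis/deacetylation of this pyranone.

**Step 2**
Reactants: 4 3-(3-hydroxyphenyl)propanoic acid
Product: 5 benzyl 3-[3-(benzyloxy)phenyl]propanoate
Conditions: BnBr (2.5 equiv), K2CO3 (3 equiv), DMF, 60 °C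
Reagents that add atoms: benzyl bromide, BrCc1ccccc1
Why: Williamson etherification of the phenol and O-alkylation of the carboxylate proceed together with excess benzyl bromide, masking the phenol for all later base and organometallic steps.

**Step 3**
Reactants: 5 benzyl 3-[3-(benzyloxy)phenyl]propanoate
Product: 6 3-[3-(benzyloxy)phenyl]-N-methoxy-N-methylpropanamide
Conditions: MeNH(OMe)·HCl (1.5 equiv), iPrMgCl (3 equiv), THF, −20 → 0 °C; then cold 1 M HCl
Reagents that add atoms: N,O-dimethylhydroxylamine hydrochloride, CNOC.Cl
Why: The chloromagnesium amide formed from the amine salt and iPrMgCl at −20 °C attacks the ester faster than the Grignard reagent itself does, so direct ester aminolysis should give the Weinreb amide.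

**Step 4**
Reactants: 3 methyl 3,5-dioxohexanoate; 6 3-[3-(benzyloxy)phenyl]-N-methoxy-N-methylpropanamide
Product: 8 methyl 9-[3-(benzyloxy)phenyl]-3,5,7-trioxononanoate, via trilithium trianion of methyl 3,5-dioxohexanoate 7 (not isolated)
Conditions: 3 (1.5 equiv), LDA (4.6 equiv, commercial solution), THF, 0 °C, 1 h; then 6 (1.0 equiv), −78 → 0 °C; cold 1 M HCl to pH 3–4, rapid extraction, crude 8 used at once
Reagents that add atoms: none
Why: Polyanion C-acylation (Claisen type): the trianion reacts at its last-formed, most basic terminal carbanion (the former C6 methyl), and the amide holds the product as an N,O-chelated tetrahedral lithium adduct until the acidic quench, so neither over-addition nor proton transfer from the new triketone should drain the nucleophile.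

**Step 5**
Reactants: 8 methyl 9-[3-(benzyloxy)phenyl]-3,5,7-trioxononanoate
Product: 10 methyl 2-{2-[3-(benzyloxy)phenyl]ethyl}-4,6-dihydroxybenzoate, via cyclic aldol adduct 9 (not isolated)
Conditions: 1 M aq KOH (3 equiv), THF, 0 °C → rt; then 1 M HCl to pH 2 (a pH 9 aqueous buffer is the gentler setting of the same step)
Reagents that add atoms: none
Why: Hydroxide converts 8 into its enolates, and the carbanion at chain C-2 (between the ester and the C-3 ketone) adds to the C-7 ketone, the only carbonyl it can reach through a six-membered transition state; the β-hydroxy ketone 9 then loses water and the two remaining ring carbonyls enolise, so the sequence ends irreversibly in the aromatic resorcylate. The closest known reaction type is the base-mediated aldol aromatisation of 3,5,7-triketo esters to β-resorcylates, the laboratory counterpart of bibenzyl-synthase folding. Ring A closes by forming the chain C-2–C-7 bond (C2–C1 of ring A in the target) in a 6-exo-trig mode with respect to the C-7 carbonyl (6-enolendo for the C-2/C-3 enolate), both favoured. No stereocentre results: the two centres of 9 form without control and are destroyed on dehydration. The step needs aldol closure to beat Claisen closure of chain C-6 onto the ester (acylphloroglucinol), O-cyclisation to a pyranone or pyrone, and aldol attack from the C-8 methylene; dilute aqueous hydroxide at or below room temperature should secure this because a ketone is a better acceptor than an ester that is part of a β-keto ester enolate, and because only the doubly activated C-2, C-4 and C-6 positions are deprotonated. Short exposure and the deactivating ortho-phenoxide should keep the methyl ester from being saponified.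

**Step 6**
Reactants: 10 methyl 2-{2-[3-(benzyloxy)phenyl]ethyl}-4,6-dihydroxybenzoate
Product: 11 methyl 2-{2-[3-(benzyloxy)phenyl]ethyl}-4,6-dimethoxybenzoate
Conditions: MeI (5 equiv), K2CO3 (4 equiv), acetone, reflux
Reagents that add atoms: iodomethane, CI
Why: Williamson O-methylation of both phenols, with excess methyl iodide and heating because the C6 hydroxyl is hydrogen-bonded to the ester carbonyl and reacts slowly.

**Step 7**
Reactants: 11 methyl 2-{2-[3-(benzyloxy)phenyl]ethyl}-4,6-dimethoxybenzoate
Product: 12 (2-{2-[3-(benzyloxy)phenyl]ethyl}-4,6-dimethoxyphenyl)methanol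
Conditions: LiAlH4 (2 equiv), THF, 0 °C → reflux; H2O / 15% aq NaOH / H2O work-up
Reagents that add atoms: none
Why: Hydride reduction of the doubly ortho-substituted, electron-rich benzoate needs LiAlH4 with heating and should stop at the benzylic alcohol, the basic work-up avoiding ionisation of the acid-labile 2,4-dimethoxybenzyl alcohol.

**Step 8**
Reactants: 12 (2-{2-[3-(benzyloxy)phenyl]ethyl}-4,6-dimethoxyphenyl)methanol
Product: 13 2-{2-[3-(benzyloxy)phenyl]ethyl}-4,6-dimethoxybenzaldehyde
Conditions: activated MnO2 (15 equiv), CH2Cl2, rt
Reagents that add atoms: none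
Why: Activated manganese dioxide oxidises benzylic alcohols selectively to aldehydes under neutral conditions, without over-oxidation and without acid that would ionise the substrate.

**Step 9**
Reactants: 13 2-{2-[3-(benzyloxy)phenyl]ethyl}-4,6-dimethoxybenzaldehyde; 14 1-(benzyloxy)-4-bromobenzene
Product: 16 [4-(benzyloxy)phenyl](2-{2-[3-(benzyloxy)phenyl]ethyl}-4,6-dimethoxyphenyl)methanol, via [4-(benzyloxy)phenyl]magnesium bromide 15 (not isolated)
Conditions: 14 (1.5 equiv), Mg turnings, I2 (cat.), THF, reflux; then 13, THF, 0 °C → rt; sat. aq NH4Cl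
Reagents that add atoms: none
Why: Grignard addition of the aryl magnesium bromide to the aldehyde forms the C7–aryl bond, and the new carbinol centre arises as a racemate, which does not matter because it becomes a methylene in step 10.

**Step 10**
Reactants: 16 [4-(benzyloxy)phenyl](2-{2-[3-(benzyloxy)phenyl]ethyl}-4,6-dimethoxyphenyl)methanol
Product: 17 Gymcononopin D
Conditions: H2 (1 atm), 10% Pd/C, EtOAc–AcOH (10:1), rt
Reagents that add atoms: none
Why: Palladium-catalysed hydrogenolysis should cleave both benzyl ethers and, assisted by acetic acid, the doubly benzylic C–OH bond flanked by two electron-rich arenes, giving the diarylmethane and both free phenols in one operation.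

**Compound list**
1 | dehydroacetic acid | CC(=O)C1=C(O)C=C(C)OC1=O | starting material
2 | methyl 2-acetyl-3,5-dioxohexanoate (not isolated) | COC(=O)C(C(C)=O)C(=O)CC(C)=O | intermediate
3 | methyl 3,5-dioxohexanoate | COC(=O)CC(=O)CC(C)=O | intermediate
4 | 3-(3-hydroxyphenyl)propanoic acid | OC(=O)CCc1cccc(O)c1 | starting material
5 | benzyl 3-[3-(benzyloxy)phenyl]propanoate | O=C(CCc1cccc(OCc2ccccc2)c1)OCc1ccccc1 | intermediate
6 | 3-[3-(benzyloxy)phenyl]-N-methoxy-N-methylpropanamide | CON(C)C(=O)CCc1cccc(OCc2ccccc2)c1 | intermediate
7 | trilithium trianion of methyl 3,5-dioxohexanoate (not isolated) | [Li+].[Li+].[Li+].[CH2-]C(=O)[CH-]C(=O)[CH-]C(=O)OC | intermediate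
8 | methyl 9-[3-(benzyloxy)phenyl]-3,5,7-trioxononanoate | COC(=O)CC(=O)CC(=O)CC(=O)CCc1cccc(OCc2ccccc2)c1 | intermediate
9 | methyl 2-{2-[3-(benzyloxy)phenyl]ethyl}-2-hydroxy-4,6-dioxocyclohexane-1-carboxylate (cyclic aldol adduct, mixture of stereoisomers, not isolated) | COC(=O)C1C(=O)CC(=O)CC1(O)CCc1cccc(OCc2ccccc2)c1 | intermediate
10 | methyl 2-{2-[3-(benzyloxy)phenyl]ethyl}-4,6-dihydroxybenzoate | COC(=O)c1c(O)cc(O)cc1CCc1cccc(OCc2ccccc2)c1 | intermediate
11 | methyl 2-{2-[3-(benzyloxy)phenyl]ethyl}-4,6-dimethoxybenzoate | COC(=O)c1c(OC)cc(OC)cc1CCc1cccc(OCc2ccccc2)c1 | intermediate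
12 | (2-{2-[3-(benzyloxy)phenyl]ethyl}-4,6-dimethoxyphenyl)methanol | OCc1c(OC)cc(OC)cc1CCc1cccc(OCc2ccccc2)c1 | intermediate
13 | 2-{2-[3-(benzyloxy)phenyl]ethyl}-4,6-dimethoxybenzaldehyde | O=Cc1c(OC)cc(OC)cc1CCc1cccc(OCc2ccccc2)c1 | intermediate
14 | 1-(benzyloxy)-4-bromobenzene | Brc1ccc(OCc2ccccc2)cc1 | starting material
15 | [4-(benzyloxy)phenyl]magnesium bromide (not isolated) | Br[Mg]c1ccc(OCc2ccccc2)cc1 | intermediate
16 | [4-(benzyloxy)phenyl](2-{2-[3-(benzyloxy)phenyl]ethyl}-4,6-dimethoxyphenyl)methanol (racemic) | OC(c1ccc(OCc2ccccc2)cc1)c1c(OC)cc(OC)cc1CCc1cccc(OCc2ccccc2)c1 | intermediate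
17 | Gymcononopin D, 3-{2-[2-(4-hydroxybenzyl)-3,5-dimethoxyphenyl]ethyl}phenol (achiral) | COc1cc(CCc2cccc(O)c2)c(Cc2ccc(O)cc2)c(OC)c1 | target

**Count**
Total steps: 10. Longest linear sequence: 9 steps (4 → 5 → 6 → 8 → 10 → 11 → 12 → 13 → 16 → 17, steps 2–10).

**Steps most likely to fail**

Step 4. Proton transfer from the α-methylene of the amide to the strongly basic trianion, or cyclisation of the triketo ester during work-up, may leave little acyclic product. The fallback sets out from amide 6 and comes back at triketo ester 8. Commercial 2,2,6-trimethyl-4H-1,3-dioxin-4-one is deprotonated with LiHMDS (THF, −78 °C) and C-acetylated with acetyl chloride to give 2,2-dimethyl-6-(2-oxopropyl)-4H-1,3-dioxin-4-one F1. Its less basic dianion (LDA, 2 equiv, THF, −78 °C) is acylated at the terminal methyl by 6 to give the storable 6-{6-[3-(benzyloxy)phenyl]-2,4-dioxohexyl}-2,2-dimethyl-4H-1,3-dioxin-4-one F2. Heating F2 with methanol in toluene (110 °C) expels acetone by retro-[4+2] cleavage, and methanol traps the acylketene as the methyl ester, which is 8, unveiled only just before the cyclisation.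

Step 5. Ring closure onto the ester carbonyl (Claisen), O-cyclisation to a pyranone or pyrone, or saponification may compete with the aldol closure. The fallback sets out from amide 6 and comes back at resorcylate 10; it builds ring A by a Michael–Dieckmann sequence and dehydrogenation instead. DIBAL-H (THF, −78 °C) reduces 6 to 3-[3-(benzyloxy)phenyl]propanal F3. Wittig olefination with 1-(triphenylphosphoranylidene)propan-2-one (toluene, 80 °C) gives (E)-6-[3-(benzyloxy)phenyl]hex-3-en-2-one F4. Conjugate addition of dimethyl malonate followed by Dieckmann closure (NaOMe, MeOH, reflux) gives methyl 6-{2-[3-(benzyloxy)phenyl]ethyl}-2,4-dioxocyclohexane-1-carboxylate F5. Bromination and dehydrobromination (Br2, 1 equiv, DMF, 0 → 80 °C) aromatise F5 to 10.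

Step 10. Hydrogenolysis may stall at the carbinol stage once the benzyl ethers are gone, through slow C–O cleavage or catalyst deactivation. The fallback sets out from carbinol 16 and comes back at target 17. Ionic deoxygenation with Et3SiH/TFA (CH2Cl2, 0 °C) first removes the carbinol oxygen through the stabilised diarylmethyl cation to give 1-{2-[3-(benzyloxy)phenyl]ethyl}-2-[4-(benzyloxy)benzyl]-3,5-dimethoxybenzene F6. Plain hydrogenolysis of the two benzyl ethers (H2, Pd/C, EtOAc–MeOH, rt) then gives 17.

**Further compounds**
F1 | step 4 | 2,2-dimethyl-6-(2-oxopropyl)-4H-1,3-dioxin-4-one | CC(=O)CC1=CC(=O)OC(C)(C)O1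
F2 | step 4 | 6-{6-[3-(benzyloxy)phenyl]-2,4-dioxohexyl}-2,2-dimethyl-4H-1,3-dioxin-4-one | CC1(C)OC(=O)C=C(CC(=O)CC(=O)CCc2cccc(OCc3ccccc3)c2)O1
F3 | step 5 | 3-[3-(benzyloxy)phenyl]propanal | O=CCCc1cccc(OCc2ccccc2)c1
F4 | step 5 | (E)-6-[3-(benzyloxy)phenyl]hex-3-en-2-one | CC(=O)/C=C/CCc1cccc(OCc2ccccc2)c1
F5 | step 5 | methyl 6-{2-[3-(benzyloxy)phenyl]ethyl}-2,4-dioxocyclohexane-1-carboxylate (mixture of stereoisomers) | COC(=O)C1C(=O)CC(=O)CC1CCc1cccc(OCc2ccccc2)c1
F6 | step 10 | 1-{2-[3-(benzyloxy)phenyl]ethyl}-2-[4-(benzyloxy)benzyl]-3,5-dimethoxybenzene | COc1cc(CCc2cccc(OCc3ccccc3)c2)c(Cc2ccc(OCc3ccccc3)cc2)c(OC)c1
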